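**Plan**

- Retrosynthesis: the C4-C4a aryl ketone bond of ring C is cut first, then the C2-O1 ether bond, then the carbinol C-H bond at the future C2. This leads back to a ring B β-keto ester and a ring A phenol.
- Enabling feature: once C4-C4a is cut, ring A is a 3,4,5-trimethoxyphenoxy group with a mirror plane through C8a and C6. The two carbons ortho to O1 (future C4a and C8) are therefore identical, and closure at either can only give the 5,6,7-trimethoxy pattern.
- Forward: keto ester 1 already holds ring B and the C2-C3-C4 chain. Hydrogenation gives carbinol 2, phenol 3 brings in ring A through O1 (ether 4), the ester is cleaved (acid 5), and ring C is closed last through mixed anhydride 6 to give target 7.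
- Stereochemistry: the only stereocenter, C2, is set as R by catalyst-controlled Noyori hydrogenation and inverted once to S in the Mitsunobu step. No later step makes or breaks a bond at C2.

Key step: step 4

Assumption: keto ester 1, phenol 3 and both enantiomers of the BINAP ruthenium catalyst are bought. The facial sense of the hydrogenation is taken to be the one established for aryl β-keto esters, unchanged by the two methoxy groups of ring B. Flavanone numbering (O1, C2, C3, C4, C4a, C5 to C8, C8a, primed ring B) is used throughout.

**Route**

Step 1
Reactants: 1 ethyl 3-(3,4-dimethoxyphenyl)-3-oxopropanoate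
Product: 2 ethyl (3R)-3-(3,4-dimethoxyphenyl)-3-hydroxypropanoate
Conditions: H2 (50 atm), RuCl2[(S)-BINAP] (0.5 mol%), EtOH, 40 °C
Reagents that add atoms: none
Why: Noyori asymmetric hydrogenation, in which the β-keto ester chelates divalent ruthenium through both carbonyl oxygens and the (S)-BINAP ligand directs hydride to one ketone face, in the sense that turns acetoacetates into (S)-3-hydroxybutanoates and therefore gives the (R)-carbinol here, where the aryl group outranks CH2CO2Et.

Step 2
Reactants: 2 ethyl (3R)-3-(3,4-dimethoxyphenyl)-3-hydroxypropanoate; 3 3,4,5-trimethoxyphenol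
Product: 4 ethyl (3S)-3-(3,4-dimethoxyphenyl)-3-(3,4,5-trimethoxyphenoxy)propanoate
Conditions: 3 (1.3 equiv), PPh3 (1.5 equiv), DIAD (1.5 equiv, added last), toluene, -20 to 0 °C
Reagents that add atoms: none
Why: Mitsunobu etherification, in which the alcohol is activated as its alkoxyphosphonium ion and displaced by the phenoxide of 3 (pKa about 10) in an SN2 reaction with inversion, so the (R)-carbinol becomes the (S)-aryl ether, with the nonpolar solvent and low temperature chosen to hold back ionization of the electron-rich benzylic centre and elimination.

Step 3
Reactants: 4 ethyl (3S)-3-(3,4-dimethoxyphenyl)-3-(3,4,5-trimethoxyphenoxy)propanoate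
Product: 5 (3S)-3-(3,4-dimethoxyphenyl)-3-(3,4,5-trimethoxyphenoxy)propanoic acid
Conditions: LiOH·H2O (2 equiv), THF/H2O 3:1, 0 °C; then 0.5 M HCl to pH 4 at 0 °C, EtOAc extraction, azeotropic drying
Reagents that add atoms: lithium hydroxide, [Li+].[OH-]; water, O (one oxygen of this pair becomes the carboxyl OH)
Why: Saponification (BAc2 ester hydrolysis), in which hydroxide attack at the ester carbonyl at 0 °C should be much faster than the α-deprotonation that would expel the aryloxide by E1cB elimination, and the stereocenter, β to the carbonyl, is not touched.

Step 4
Reactants: 5 (3S)-3-(3,4-dimethoxyphenyl)-3-(3,4,5-trimethoxyphenoxy)propanoic acid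
Product: 7 (2S)-5,6,7,3',4'-pentamethoxyflavanone, via mixed trifluoroacetic anhydride 6 (not isolated)
Conditions: (CF3CO)2O (1.5 equiv), CH2Cl2 (0.05 M), -20 to 0 °C; poured into cold pH 7 phosphate buffer
Reagents that add atoms: trifluoroacetic anhydride, O=C(OC(=O)C(F)(F)F)C(F)(F)F (its trifluoroacetyl group is carried by intermediate 6 only; none of its atoms remain in 7)
Why: Acid 5 and trifluoroacetic anhydride give mixed anhydride 6, whose acyl carbon (as the free acylium ion or its tight ion pair with trifluoroacetate) is attacked by a ring A carbon next to the ether oxygen, and loss of the ring proton restores aromaticity and leaves the new C4-C4a bond. The reaction type is the known intramolecular Friedel-Crafts acylation of 3-aryloxypropanoic acids to chroman-4-ones. Ring C closes as a six-membered ring in a 6-exo mode, the C=O bond of the electrophile staying outside the ring (6-exo-trig on the anhydride carbonyl, 6-exo-dig on the acylium ion). No stereocenter is created, and C2 is carried over from 5 with none of its bonds made or broken. Regioselectivity within ring A is not needed because its two open carbons are mirror images, and site selectivity over ring B (closure at C6' would give a five-membered indanone) is secured because the attacked carbon has oxygen donors at both ortho positions and at the para position (O1, 5-OMe and 7-OMe in product numbering), whereas C6' has a single para methoxy group. The last demand, that the benzylic C2-O1 bond does not ionize, is met by using no acid stronger than the trifluoroacetic acid released, in dilute CH2Cl2 at or below 0 °C, followed by a cold neutral quench.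

**Compound list**

1 | ethyl 3-(3,4-dimethoxyphenyl)-3-oxopropanoate | CCOC(=O)CC(=O)c1ccc(OC)c(OC)c1 | starting material
2 | ethyl (3R)-3-(3,4-dimethoxyphenyl)-3-hydroxypropanoate | COc1ccc([C@@H](CC(=O)OCC)O)cc1OC | intermediate
3 | 3,4,5-trimethoxyphenol | COc1cc(O)cc(OC)c1OC | starting material
4 | ethyl (3S)-3-(3,4-dimethoxyphenyl)-3-(3,4,5-trimethoxyphenoxy)propanoate | COc1ccc([C@H](CC(=O)OCC)Oc2cc(OC)c(OC)c(OC)c2)cc1OC | intermediate
5 | (3S)-3-(3,4-dimethoxyphenyl)-3-(3,4,5-trimethoxyphenoxy)propanoic acid | COc1ccc([C@H](CC(=O)O)Oc2cc(OC)c(OC)c(OC)c2)cc1OC | intermediate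
6 | (3S)-3-(3,4-dimethoxyphenyl)-3-(3,4,5-trimethoxyphenoxy)propanoic trifluoroacetic anhydride | COc1ccc([C@H](CC(=O)OC(=O)C(F)(F)F)Oc2cc(OC)c(OC)c(OC)c2)cc1OC | intermediate
7 | (2S)-5,6,7,3',4'-pentamethoxyflavanone, (2S)-2-(3,4-dimethoxyphenyl)-5,6,7-trimethoxychroman-4-one | COc1ccc([C@@H]2CC(=O)c3c(cc(OC)c(OC)c3OC)O2)cc1OC | target

**Step count and risks**

Total step count: 4. Longest linear sequence: 4 steps (1 to 2 to 4 to 5 to 7); phenol 3 enters in step 2.

Steps most likely to fail:

1. Step 2 (Mitsunobu etherification).
   - What may go wrong: the alkoxyphosphonium ion may ionize at the electron-rich benzylic carbon, which would erode the enantiomeric purity and allow C-alkylation of the very nucleophilic phenol. The activated alcohol may also undergo β-elimination toward the cinnamate, since the α-hydrogens are acidified by the ester.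
   - Fallback: it sets out from 1 and forms the aryl-oxygen bond instead of the C2-O1 bond, so the stereocenter is never a reaction site. Hydrogenation of 1 with the enantiomeric catalyst RuCl2[(R)-BINAP] would give ethyl (3S)-3-(3,4-dimethoxyphenyl)-3-hydroxypropanoate F1. Chan-Lam O-arylation of F1 with commercial 3,4,5-trimethoxyphenylboronic acid (Cu(OAc)2, DMAP, 4 Å molecular sieves, CH2Cl2, O2, room temperature; divalent copper, near-neutral medium) would then give the aryl ether with retention. The route is rejoined at 4.

2. Step 4 (ring closure).
   - What may go wrong: the trifluoroacetic acid released may promote ionization of the benzylic C2-O1 bond, in 5, in 6 or in the product (there by ring opening to the 2'-hydroxychalcone and reclosure), with loss of configuration at C2. Competing C-trifluoroacetylation of ring A by the excess anhydride is a lesser concern.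
   - Fallback: it sets out from 5 and makes the same C4-C4a bond and the same ring C with reversed polarity and no acid. Carbodiimide coupling of 5 with N,O-dimethylhydroxylamine hydrochloride (EDC·HCl, HOBt, N-methylmorpholine, CH2Cl2, 0 °C) would give the Weinreb amide (3S)-3-(3,4-dimethoxyphenyl)-N-methoxy-N-methyl-3-(3,4,5-trimethoxyphenoxy)propanamide F2. N-Bromosuccinimide (1.0 equiv, MeCN, -20 °C) should brominate ring A at one of its two equivalent carbons next to the ether oxygen, the most electron-rich CH in the molecule, to give (3S)-3-(2-bromo-3,4,5-trimethoxyphenoxy)-3-(3,4-dimethoxyphenyl)-N-methoxy-N-methylpropanamide F3. Bromine-lithium exchange (n-BuLi, THF, -78 °C) and attack of the aryllithium on the amide carbonyl (Parham-type anionic cyclization) would close ring C. The ketone stays masked as the chelated tetrahedral adduct until a cold NH4Cl quench, and the route is rejoined at 7.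

3. Step 3 (ester cleavage).
   - What may go wrong: base-induced β-elimination of the aryloxide (retro-oxa-Michael, E1cB) from the ester enolate may compete with hydrolysis, destroying the ether linkage.
   - Fallback: it sets out from 4 and reaches the acid by a change of oxidation level, with no hydroxide. LiBH4 (THF, 0 °C to room temperature) would reduce the ester to (3S)-3-(3,4-dimethoxyphenyl)-3-(3,4,5-trimethoxyphenoxy)propan-1-ol F4. TEMPO (catalytic) with PhI(OAc)2 in MeCN/pH 7 buffer would oxidize the primary alcohol to the carboxylic acid. The route is rejoined at 5.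

Further compounds
F1 | step 2 | ethyl (3S)-3-(3,4-dimethoxyphenyl)-3-hydroxypropanoate | COc1ccc([C@H](CC(=O)OCC)O)cc1OC
F2 | step 4 | (3S)-3-(3,4-dimethoxyphenyl)-N-methoxy-N-methyl-3-(3,4,5-trimethoxyphenoxy)propanamide | COc1ccc([C@H](CC(=O)N(C)OC)Oc2cc(OC)c(OC)c(OC)c2)cc1OC
F3 | step 4 | (3S)-3-(2-bromo-3,4,5-trimethoxyphenoxy)-3-(3,4-dimethoxyphenyl)-N-methoxy-N-methylpropanamide | COc1ccc([C@H](CC(=O)N(C)OC)Oc2cc(OC)c(OC)c(OC)c2Br)cc1OC
F4 | step 3 | (3S)-3-(3,4-dimethoxyphenyl)-3-(3,4,5-trimethoxyphenoxy)propan-1-ol | COc1ccc([C@H](CCO)Oc2cc(OC)c(OC)c(OC)c2)cc1OC
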